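Retrosynthetic cuts, in order: the eight O-Si bonds of a persilylated precursor; the aryl-vinyl bond of the stilbene arm (to an aryl bromide and a styrene); the bond from the stereogenic CH to C5 of the styryl-bearing resorcinol ring, together with one C-H of the adjacent CH2 (to a stilbene and 4-bromoresorcinol); the C=C of that stilbene (Wittig).
Enabling feature: the stereogenic CH is the benzylic carbon of the unsubstituted 2,4-dihydroxyphenyl ring, ortho to its 2-OH and para to its 4-O, so it is the exocyclic carbon of an ortho-quinone methide. The other ring is attached through the carbon ortho to one OH and para to the other, the innate Friedel-Crafts site of a resorcinol.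
Forward: no ring is made and all four benzene rings are bought. One silylated 3,5-dihydroxybenzaldehyde feeds both 3,5-dioxygenated rings, a Wittig reaction gives the 2-hydroxystilbene, the chiral acid joins it to 4-bromoresorcinol, a Heck reaction replaces bromine by the second styryl arm, and fluoride frees the phenols.
Stereochemistry: the single stereocentre (S) is set by the chiral Brønsted acid in the hydroarylation and is not touched afterwards. The E olefin comes from the Heck step.

Key step: step 7

Assumption: the sense of induction cannot be predicted for this substrate pair, so the enantiomer of the acid that leads to the S product is assigned by a test reaction, and the configuration is to be checked by anomalous-dispersion X-ray analysis of the bromide made in the key step.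

Step 1
Reactants: 1 3,5-dihydroxybenzaldehyde
Product: 2 3,5-bis(triisopropylsilyloxy)benzaldehyde
Conditions: TIPSCl (2.4 equiv), imidazole (5 equiv), DMF, 0 °C to rt
Reagents that add atoms: triisopropylsilyl chloride, CC(C)[Si](Cl)(C(C)C)C(C)C
Why: Standard phenol silylation with silyl chloride and imidazole caps both unhindered phenols, and TIPS is chosen because it survives ylides, Brønsted acid and palladium/amine and shields the neighbouring ring positions.

Step 2
Reactants: 2 3,5-bis(triisopropylsilyloxy)benzaldehyde
Product: 3 3,5-bis(triisopropylsilyloxy)styrene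
Conditions: Ph3PCH3Br (1.4 equiv), KOt-Bu (1.3 equiv), THF, 0 °C to rt
Reagents that add atoms: methyltriphenylphosphonium bromide, C[P+](c1ccccc1)(c1ccccc1)c1ccccc1.[Br-]
Why: Wittig methylenation of a non-enolisable aromatic aldehyde with the unstabilised ylide is reliable, and aryl TIPS ethers tolerate the ylide at or below room temperature.

Step 3
Reactants: 4 2,4-dihydroxybenzaldehyde
Product: 5 2-hydroxy-4-(triisopropylsilyloxy)benzaldehyde
Conditions: TIPSCl (1.05 equiv), imidazole (2 equiv), CH2Cl2, 0 °C
Reagents that add atoms: triisopropylsilyl chloride, CC(C)[Si](Cl)(C(C)C)C(C)C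
Why: Site-selective silylation is expected because the 2-OH is hydrogen-bonded to the aldehyde oxygen and flanked by the formyl group, so one equivalent of the bulky chloride should take the more acidic, unhindered 4-OH.

Step 4
Reactants: 5 2-hydroxy-4-(triisopropylsilyloxy)benzaldehyde
Product: 6 2-(hydroxymethyl)-5-(triisopropylsilyloxy)phenol
Conditions: NaBH4 (1 equiv), THF/MeOH, 0 °C; pH 7 buffer
Reagents that add atoms: none
Why: Borohydride reduction of the aldehyde leaves the aryl silyl ether alone, and the neutral quench keeps the ionisation-prone ortho-hydroxybenzyl alcohol from losing water.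

Step 5
Reactants: 6 2-(hydroxymethyl)-5-(triisopropylsilyloxy)phenol
Product: 7 [2-hydroxy-4-(triisopropylsilyloxy)benzyl]triphenylphosphonium bromide
Conditions: Ph3P·HBr (1 equiv), MeCN, 60 °C
Reagents that add atoms: triphenylphosphine hydrobromide, Br.c1ccc(cc1)P(c1ccccc1)c1ccccc1
Why: In this standard phosphonium salt formation from an ortho-hydroxybenzyl alcohol, the acid ionises the electron-rich benzylic alcohol and triphenylphosphine captures the cation faster than it can oligomerise, while the aryl TIPS ether is stable to this weak acid.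

Step 6
Reactants: 7 [2-hydroxy-4-(triisopropylsilyloxy)benzyl]triphenylphosphonium bromide, 2 3,5-bis(triisopropylsilyloxy)benzaldehyde
Product: 9 (E)-2-[3,5-bis(triisopropylsilyloxy)styryl]-5-(triisopropylsilyloxy)phenol, via phenoxide ylide 8 (not isolated)
Conditions: LiHMDS (2.2 equiv), THF, -78 to 0 °C; then 2, 0 °C to rt; aq NH4Cl
Reagents that add atoms: none
Why: In this Wittig olefination two equivalents of base give the semi-stabilised phenoxide ylide 8, which condenses with the non-enolisable aldehyde 2, and any Z isomer formed beside the E isomer drawn is carried along because step 7 erases the olefin geometry.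

Step 7
Reactants: 9 (E)-2-[3,5-bis(triisopropylsilyloxy)styryl]-5-(triisopropylsilyloxy)phenol, 10 4-bromoresorcinol
Product: 12 (S)-4-bromo-6-{2-[3,5-bis(triisopropylsilyloxy)phenyl]-1-[2-hydroxy-4-(triisopropylsilyloxy)phenyl]ethyl}benzene-1,3-diol, via ortho-quinone methide 11 (not isolated)
Conditions: 10 (3 equiv), the enantiomer of 3,3'-bis(2,4,6-triisopropylphenyl)-1,1'-binaphthyl-2,2'-diyl N-triflylphosphoramide (10 mol %) that gives (S)-12, toluene/CH2Cl2, 4 Å MS, -20 °C to rt, Ar
Reagents that add atoms: none
Why: Proposed new method: the chiral acid should protonate 9 at the olefin carbon bound to the 3,5-disilyloxyphenyl ring, since only then is the charge taken up by the free 2-OH and the 4-silyloxy oxygen, giving ortho-quinone methide 11 as a hydrogen-bonded ion pair that is the same from E- or Z-9. The conjugate base holds the oxygen of 11 through one basic site and the C1-OH of 10 through another, C6 of 10 attacks the exocyclic carbon in a Friedel-Crafts alkylation, and rearomatisation returns the proton to the catalyst, so one C-C and one C-H bond form across the olefin and no ring closes. The closest known reaction type is the chiral-phosphoric-acid-catalysed hydroarylation or transfer hydrogenation of ortho-hydroxystyrenes and the addition of indoles, naphthols and electron-rich phenols to ortho-quinone methides made in situ; new here are the β-aryl (stilbene) olefin, which loses conjugation on protonation and therefore calls for the more acidic N-triflylphosphoramide, and the brominated resorcinol nucleophile. The new stereocentre is controlled only by the catalyst, whose 3,3'-aryl pocket leaves one face of planar 11 open to the bound arene (S wanted). Site selectivity on 10 comes from bromine occupying C4 and from the crowding of C2 between two hydroxyls, which leaves C6, ortho to one OH and para to the other. Cross-coupling over self-coupling is secured by the TIPS groups of 9, which remove hydrogen-bond handles and shield its ring carbons, and by the excess of 10, which should outrun [4+2] dimerisation of 11 with 9.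

Step 8
Reactants: 12 (S)-4-bromo-6-{2-[3,5-bis(triisopropylsilyloxy)phenyl]-1-[2-hydroxy-4-(triisopropylsilyloxy)phenyl]ethyl}benzene-1,3-diol
Product: 13 tris(tert-butyldimethylsilyl) ether of 12, (S)-configured aryl bromide with all six oxygens silylated
Conditions: TBSOTf (4.5 equiv), 2,6-lutidine (7 equiv), CH2Cl2, 0 °C to rt
Reagents that add atoms: tert-butyldimethylsilyl triflate, CC(C)(C)[Si](C)(C)OS(=O)(=O)C(F)(F)F
Why: Silyl triflate/2,6-lutidine silylation is strong enough for the two hindered phenols next to the triarylethane carbon, masks the acidic OH groups ahead of the palladium step, and its buffered medium cannot ionise the benzylic stereocentre.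

Step 9
Reactants: 13 tris(tert-butyldimethylsilyl) ether of 12, 3 3,5-bis(triisopropylsilyloxy)styrene
Product: 14 fully silylated target, (S,E)-configured, with five TIPS and three TBS ethers
Conditions: 3 (1.5 equiv), Pd(Pt-Bu3)2 (5 mol %), Cy2NMe (1.5 equiv), toluene, 80 °C, Ar
Reagents that add atoms: none
Why: In this Mizoroki-Heck reaction the bulky electron-rich phosphine makes oxidative addition into the electron-rich, ortho-substituted aryl bromide feasible, insertion at the terminal carbon of 3 followed by syn β-hydride elimination gives the E-stilbene, and the stereocentre, attached meta to the reacting carbon, takes no part.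

Step 10
Reactants: 14 fully silylated target
Product: 15 4-[(1S)-1-(2,4-dihydroxyphenyl)-2-(3,5-dihydroxyphenyl)ethyl]-6-[(E)-2-(3,5-dihydroxyphenyl)ethenyl]benzene-1,3-diol (CNP0376747.1)
Conditions: TBAF/AcOH (1:1, 12 equiv each), THF, 0 °C to rt, Ar, exclusion of light
Reagents that add atoms: none
Why: Fluoride-driven desilylation cleaves all eight aryl silyl ethers in one operation, and acetic acid protonates each phenoxide as it forms, so neither base-induced air oxidation nor acid-induced retro-Friedel-Crafts ionisation of the stereocentre should set in.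

Compound list
1 | 3,5-dihydroxybenzaldehyde | O=Cc1cc(O)cc(O)c1 | starting material
2 | 3,5-bis(triisopropylsilyloxy)benzaldehyde | O=Cc1cc(O[Si](C(C)C)(C(C)C)C(C)C)cc(O[Si](C(C)C)(C(C)C)C(C)C)c1 | intermediate
3 | 3,5-bis(triisopropylsilyloxy)styrene | C=Cc1cc(O[Si](C(C)C)(C(C)C)C(C)C)cc(O[Si](C(C)C)(C(C)C)C(C)C)c1 | intermediate
4 | 2,4-dihydroxybenzaldehyde | O=Cc1ccc(O)cc1O | starting material
5 | 2-hydroxy-4-(triisopropylsilyloxy)benzaldehyde | O=Cc1ccc(O[Si](C(C)C)(C(C)C)C(C)C)cc1O | intermediate
6 | 2-(hydroxymethyl)-5-(triisopropylsilyloxy)phenol | OCc1ccc(O[Si](C(C)C)(C(C)C)C(C)C)cc1O | intermediate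
7 | [2-hydroxy-4-(triisopropylsilyloxy)benzyl]triphenylphosphonium bromide | Oc1cc(O[Si](C(C)C)(C(C)C)C(C)C)ccc1C[P+](c1ccccc1)(c1ccccc1)c1ccccc1.[Br-] | intermediate
8 | lithium 2-[(triphenylphosphoranylidene)methyl]-5-(triisopropylsilyloxy)phenoxide, the phenoxide ylide (not isolated) | [Li+].[O-]c1cc(O[Si](C(C)C)(C(C)C)C(C)C)ccc1C=P(c1ccccc1)(c1ccccc1)c1ccccc1 | intermediate
9 | (E)-2-[3,5-bis(triisopropylsilyloxy)styryl]-5-(triisopropylsilyloxy)phenol | Oc1cc(O[Si](C(C)C)(C(C)C)C(C)C)ccc1/C=C/c1cc(O[Si](C(C)C)(C(C)C)C(C)C)cc(O[Si](C(C)C)(C(C)C)C(C)C)c1 | intermediate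
10 | 4-bromoresorcinol (4-bromobenzene-1,3-diol) | Oc1ccc(Br)c(O)c1 | starting material
11 | (6E)-6-{2-[3,5-bis(triisopropylsilyloxy)phenyl]ethylidene}-3-(triisopropylsilyloxy)cyclohexa-2,4-dien-1-one, the ortho-quinone methide (not isolated) | O=C1C=C(O[Si](C(C)C)(C(C)C)C(C)C)C=C/C1=C\Cc1cc(O[Si](C(C)C)(C(C)C)C(C)C)cc(O[Si](C(C)C)(C(C)C)C(C)C)c1 | intermediate
12 | (S)-4-bromo-6-{2-[3,5-bis(triisopropylsilyloxy)phenyl]-1-[2-hydroxy-4-(triisopropylsilyloxy)phenyl]ethyl}benzene-1,3-diol | Brc1cc([C@@H](Cc2cc(O[Si](C(C)C)(C(C)C)C(C)C)cc(O[Si](C(C)C)(C(C)C)C(C)C)c2)c2ccc(O[Si](C(C)C)(C(C)C)C(C)C)cc2O)c(O)cc1O | intermediate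
13 | tris(tert-butyldimethylsilyl) ether of 12, (S) | Brc1cc([C@@H](Cc2cc(O[Si](C(C)C)(C(C)C)C(C)C)cc(O[Si](C(C)C)(C(C)C)C(C)C)c2)c2ccc(O[Si](C(C)C)(C(C)C)C(C)C)cc2O[Si](C)(C)C(C)(C)C)c(O[Si](C)(C)C(C)(C)C)cc1O[Si](C)(C)C(C)(C)C | intermediate
14 | fully silylated target (five TIPS, three TBS), (S,E) | CC(C)[Si](C(C)C)(C(C)C)Oc1cc(O[Si](C(C)C)(C(C)C)C(C)C)cc(/C=C/c2cc([C@@H](Cc3cc(O[Si](C(C)C)(C(C)C)C(C)C)cc(O[Si](C(C)C)(C(C)C)C(C)C)c3)c3ccc(O[Si](C(C)C)(C(C)C)C(C)C)cc3O[Si](C)(C)C(C)(C)C)c(O[Si](C)(C)C(C)(C)C)cc2O[Si](C)(C)C(C)(C)C)c1 | intermediate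
15 | 4-[(1S)-1-(2,4-dihydroxyphenyl)-2-(3,5-dihydroxyphenyl)ethyl]-6-[(E)-2-(3,5-dihydroxyphenyl)ethenyl]benzene-1,3-diol | Oc1cc(O)cc(/C=C/c2cc([C@@H](Cc3cc(O)cc(O)c3)c3ccc(O)cc3O)c(O)cc2O)c1 | target

Total step count: 10. Longest linear sequence: 8 steps (steps 3 to 10, from 4).

Steps most likely to fail

Step 7. Protonation of the conjugated stilbene may be too slow, self-alkylation or [4+2] dimerisation may compete, or facial selectivity may be poor. The fallback reaches the same quinone methide by dehydration instead of protonation, using known chemistry, and sets out from 2 and 5.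
- Aldehyde 2 is reduced with NaBH4 to [3,5-bis(triisopropylsilyloxy)phenyl]methanol F1.
- An Appel reaction (CBr4, PPh3, CH2Cl2) converts it into 3,5-bis(triisopropylsilyloxy)benzyl bromide F2.
- Slow addition to magnesium in Et2O gives 3,5-bis(triisopropylsilyloxy)benzylmagnesium bromide F3.
- Aldehyde 5 is deprotonated with NaH in THF to sodium 2-formyl-5-(triisopropylsilyloxy)phenoxide F4.
- Grignard addition to this phenoxide gives racemic 2-[3,5-bis(triisopropylsilyloxy)phenyl]-1-[2-hydroxy-4-(triisopropylsilyloxy)phenyl]ethanol F5.
- Treating this ortho-hydroxybenzyl alcohol with 10 and a 3,3'-bis(2,4,6-triisopropylphenyl)-BINOL phosphoric acid over molecular sieves is the established dehydrative quinone methide Friedel-Crafts alkylation. It is stereoconvergent through planar 11 and comes back to the route at 12.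
- Any shortfall in enantiopurity is removed by crystallisation or by chromatography on a chiral phase.

Step 9. Oxidative addition into the electron-rich, ortho-silyloxy-flanked C-Br bond may be sluggish, leaving room for protodebromination, thermal loss of aryl silyl ethers or insertion with the wrong regiochemistry. The fallback fixes the olefin geometry in a preformed vinylboron partner and sets out from 3.
- Cross-metathesis of 3 with vinylboronic acid pinacol ester (second-generation ruthenium benzylidene catalyst, CH2Cl2, 40 °C) gives (E)-2-[3,5-bis(triisopropylsilyloxy)styryl]-4,4,5,5-tetramethyl-1,3,2-dioxaborolane F6.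
- Suzuki-Miyaura coupling of this boronate with 13 (Pd(OAc)2, SPhos, K3PO4, toluene/H2O, 60 °C) comes back to the route at 14.

Step 6. The singly deprotonated salt may expel triphenylphosphine and oligomerise through a quinone methide before the ylide forms, and conversion of the aldehyde may stay low. The fallback forms the aryl-vinyl bond instead of the C=C bond and sets out from 10.
- One equivalent of TIPSCl with imidazole should silylate the hydroxyl para to bromine, because the one next to bromine is hindered, giving 2-bromo-5-(triisopropylsilyloxy)phenol F7.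
- A Mizoroki-Heck reaction of this bromophenol with 3 (Pd(Pt-Bu3)2, Cy2NMe, toluene, 80 °C) comes back to the route at 9 as the E isomer.

Further compounds
F1 | step 7 | [3,5-bis(triisopropylsilyloxy)phenyl]methanol | OCc1cc(O[Si](C(C)C)(C(C)C)C(C)C)cc(O[Si](C(C)C)(C(C)C)C(C)C)c1
F2 | step 7 | 3,5-bis(triisopropylsilyloxy)benzyl bromide | BrCc1cc(O[Si](C(C)C)(C(C)C)C(C)C)cc(O[Si](C(C)C)(C(C)C)C(C)C)c1
F3 | step 7 | 3,5-bis(triisopropylsilyloxy)benzylmagnesium bromide | Br[Mg]Cc1cc(O[Si](C(C)C)(C(C)C)C(C)C)cc(O[Si](C(C)C)(C(C)C)C(C)C)c1
F4 | step 7 | sodium 2-formyl-5-(triisopropylsilyloxy)phenoxide | [Na+].[O-]c1cc(O[Si](C(C)C)(C(C)C)C(C)C)ccc1C=O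
F5 | step 7 | racemic 2-[3,5-bis(triisopropylsilyloxy)phenyl]-1-[2-hydroxy-4-(triisopropylsilyloxy)phenyl]ethanol | OC(Cc1cc(O[Si](C(C)C)(C(C)C)C(C)C)cc(O[Si](C(C)C)(C(C)C)C(C)C)c1)c1ccc(O[Si](C(C)C)(C(C)C)C(C)C)cc1O
F6 | step 9 | (E)-2-[3,5-bis(triisopropylsilyloxy)styryl]-4,4,5,5-tetramethyl-1,3,2-dioxaborolane | CC1(C)OB(/C=C/c2cc(O[Si](C(C)C)(C(C)C)C(C)C)cc(O[Si](C(C)C)(C(C)C)C(C)C)c2)OC1(C)C
F7 | step 6 | 2-bromo-5-(triisopropylsilyloxy)phenol | Oc1cc(O[Si](C(C)C)(C(C)C)C(C)C)ccc1Br
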